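**Strategy.** The flavonol is cut at C3–C4 and C2=C3 of ring C: C3, the lone oxygen-bearing carbon lodged between the ring A ketone C4 and the ring B-bearing C2, is delivered as the carbon of an α-alkoxy phosphorus ylide. In one operation the ylide is C-acylated by a ring A benzoyl chloride and the acyl ylide then olefinates the neighbouring O1 aryl ester, whose carbonyl carbon becomes C2, closing the pyranone with O3 already installed. The precursor is a salicyloyl chloride whose phenol oxygen carries the ring B aroyl group, with MOM-masked phenols and the prenyl ether in place; fluoride and then mild acid release the target.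

Key step: step 9

Remark: the target has no stereocentre and no stereogenic double bond, so no stereocontrol is needed. Design choices: ring B acid 5 is coupled directly with a carbodiimide, the single acid chloride 10 is made with an α-chloroenamine so that no HCl meets the MOM and prenyl ethers, and O3 is freed before the MOM groups so that the catechol is only exposed under acid.

Step 1
Reactants: 1 3,4-dihydroxybenzaldehyde
Product: 2 3-hydroxy-4-(methoxymethoxy)benzaldehyde
Conditions: MOMCl (1.05 equiv), K2CO3, acetone, 0 °C to rt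
Reagents that add atoms: chloromethyl methyl ether (MOMCl), COCCl
Why: The 4-OH, para to the aldehyde, is the more acidic catechol hydroxyl, so its phenoxide forms first and should be alkylated selectively (regioselective Williamson-type O-alkylation).

Step 2
Reactants: 2 3-hydroxy-4-(methoxymethoxy)benzaldehyde, 3 prenyl bromide (1-bromo-3-methylbut-2-ene)
Product: 4 4-(methoxymethoxy)-3-[(3-methylbut-2-en-1-yl)oxy]benzaldehyde
Conditions: K2CO3, DMF, rt
Reagents that add atoms: none
Why: Williamson ether synthesis, the remaining phenoxide displacing bromide from the primary allylic halide by SN2 at the unhindered carbon.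

Step 3
Reactants: 4 4-(methoxymethoxy)-3-[(3-methylbut-2-en-1-yl)oxy]benzaldehyde
Product: 5 4-(methoxymethoxy)-3-[(3-methylbut-2-en-1-yl)oxy]benzoic acid
Conditions: NaClO2, NaH2PO4, 2-methyl-2-butene (large excess), t-BuOH/THF/H2O, 0 °C to rt
Reagents that add atoms: NaClO2 (sodium chlorite), [Na+].[O-]Cl=O
Why: Pinnick oxidation; the excess 2-methyl-2-butene traps HOCl so that the prenyl alkene and the electron-rich ring should be spared, and the buffered medium leaves the MOM acetal intact.

Step 4
Reactants: 6 2,4,5-trihydroxybenzaldehyde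
Product: 7 2-hydroxy-4,5-bis(methoxymethoxy)benzaldehyde
Conditions: MOMCl (2.05 equiv), K2CO3, acetone, argon, 0 °C to rt
Reagents that add atoms: chloromethyl methyl ether (MOMCl), COCCl
Why: The 2-OH is tied up in an intramolecular hydrogen bond to the aldehyde and is the least nucleophilic, so Williamson-type alkylation should stop after the 4- and 5-hydroxyls.

Step 5
Reactants: 5 4-(methoxymethoxy)-3-[(3-methylbut-2-en-1-yl)oxy]benzoic acid, 7 2-hydroxy-4,5-bis(methoxymethoxy)benzaldehyde
Product: 8 2-formyl-4,5-bis(methoxymethoxy)phenyl 4-(methoxymethoxy)-3-[(3-methylbut-2-en-1-yl)oxy]benzoate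
Conditions: N,N'-diisopropylcarbodiimide, DMAP (0.2 equiv), CH2Cl2, 0 °C to rt
Reagents that add atoms: none
Why: Steglich esterification, DMAP relaying the acyl group from the O-acylisourea to the hydrogen-bonded phenol under neutral conditions that spare MOM and prenyl ethers.

Step 6
Reactants: 8 2-formyl-4,5-bis(methoxymethoxy)phenyl 4-(methoxymethoxy)-3-[(3-methylbut-2-en-1-yl)oxy]benzoate
Product: 9 4,5-bis(methoxymethoxy)-2-({4-(methoxymethoxy)-3-[(3-methylbut-2-en-1-yl)oxy]benzoyl}oxy)benzoic acid
Conditions: NaClO2, NaH2PO4, 2-methyl-2-butene (large excess), t-BuOH/THF/H2O, 0 °C to rt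
Reagents that add atoms: NaClO2 (sodium chlorite), [Na+].[O-]Cl=O
Why: Pinnick oxidation at about pH 4, where the aryl ester does not hydrolyse or migrate and the scavenger protects the prenyl group.

Step 7
Reactants: 9 4,5-bis(methoxymethoxy)-2-({4-(methoxymethoxy)-3-[(3-methylbut-2-en-1-yl)oxy]benzoyl}oxy)benzoic acid
Product: 10 2-(chlorocarbonyl)-4,5-bis(methoxymethoxy)phenyl 4-(methoxymethoxy)-3-[(3-methylbut-2-en-1-yl)oxy]benzoate
Conditions: 1-chloro-N,N,2-trimethylprop-1-en-1-amine (1.1 equiv), CH2Cl2, 0 °C to rt; evaporate under high vacuum, use crude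
Reagents that add atoms: 1-chloro-N,N,2-trimethylprop-1-en-1-amine, CC(C)=C(Cl)N(C)C
Why: Acid chloride formation with an α-chloroenamine, which passes through an acyloxyiminium chloride and releases only a neutral amide, so no HCl should reach the MOM acetals, the prenyl ether or the aryl ester.

Step 8
Reactants: 11 2-(trimethylsilyl)ethoxymethyl chloride (SEM chloride), 12 triphenylphosphine
Product: 13 triphenyl{[2-(trimethylsilyl)ethoxy]methyl}phosphonium chloride
Conditions: toluene, 80 °C; filter and dry the salt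
Reagents that add atoms: none
Why: SN2 quaternisation of the phosphine by a reactive α-chloro ether, the salt precipitating from toluene.

Step 9
Reactants: 13 triphenyl{[2-(trimethylsilyl)ethoxy]methyl}phosphonium chloride, 10 2-(chlorocarbonyl)-4,5-bis(methoxymethoxy)phenyl 4-(methoxymethoxy)-3-[(3-methylbut-2-en-1-yl)oxy]benzoate
Product: 17 6,7-bis(methoxymethoxy)-2-{4-(methoxymethoxy)-3-[(3-methylbut-2-en-1-yl)oxy]phenyl}-3-[2-(trimethylsilyl)ethoxy]-4H-chromen-4-one, via alkoxymethylene ylide 14 (not isolated), via C-acylphosphonium chloride 15 (not isolated), via alkoxy acyl ylide 16 (not isolated)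
Conditions: 13 (2.2 equiv), NaN(SiMe3)2 (2.1 equiv), THF, −78 to 0 °C; then 10 (1.0 equiv) in THF added slowly at −78 °C, to rt; dilute with toluene (about 0.01 M), 80–110 °C
Reagents that add atoms: none
Why: Proposed new method: ylide 14, made with a lithium-free amide base, should add to the acid chloride carbonyl of 10 at −78 °C to give salt 15 (C3–C4 bond), a second equivalent of 14 should deprotonate 15 to the α-alkoxy acyl ylide 16, and on warming the ylide carbon of 16 should add to the adjacent aryl ester carbonyl and expel Ph3PO, which creates C2=C3. The closest known reaction type is the C-acylation of alkylidene- and silylmethylene-phosphoranes by O-acylsalicylic acid derivatives followed by intramolecular Wittig olefination of the ester to chromones and flavones; only the oxygen substituent on the ylide carbon is new, and as a donor it should make 16 more nucleophilic than the acyl ylides of the known cases, at the price of forming a tetrasubstituted alkene. Ring C is closed in the 6-exo-trig mode, C3 attacking the ester carbon that becomes C2 while O1, C8a, C4a and C4 are already linked. No stereocentre arises. The step needs chemoselection between the two acyl groups of 10, secured by the much higher electrophilicity of the acid chloride over the aryl ester of an electron-rich benzoic acid, by slow addition of 10 to an excess of 14 at −78 °C (which also suppresses O-acylation of 16 by 10), and by dilution before heating so that ring closure outruns intermolecular acyl transfer. Neither reactant has an acidic C–H, and MOM ethers, the prenyl ether and the silylethyl group are inert to the base-only conditions.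

Step 10
Reactants: 17 6,7-bis(methoxymethoxy)-2-{4-(methoxymethoxy)-3-[(3-methylbut-2-en-1-yl)oxy]phenyl}-3-[2-(trimethylsilyl)ethoxy]-4H-chromen-4-one
Product: 18 3-hydroxy-6,7-bis(methoxymethoxy)-2-{4-(methoxymethoxy)-3-[(3-methylbut-2-en-1-yl)oxy]phenyl}-4H-chromen-4-one
Conditions: Bu4NF (3 equiv), THF, rt to 60 °C; AcOH quench
Reagents that add atoms: none
Why: Fluoride-induced fragmentation of a 2-(trimethylsilyl)ethyl ether: attack at silicon should trigger β-elimination of ethene and expel the 3-oxide, a good leaving group because it is an enolate conjugated to the C4 carbonyl, while MOM and prenyl ethers are inert to fluoride.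

Step 11
Reactants: 18 3-hydroxy-6,7-bis(methoxymethoxy)-2-{4-(methoxymethoxy)-3-[(3-methylbut-2-en-1-yl)oxy]phenyl}-4H-chromen-4-one
Product: 19 3,6,7-trihydroxy-2-{4-hydroxy-3-[(3-methylbut-2-en-1-yl)oxy]phenyl}-4H-chromen-4-one (target)
Conditions: HCl (about 1 M, from conc. aqueous HCl), MeOH/THF, argon, 25–35 °C, stopped at full conversion
Reagents that add atoms: none
Why: Acid-catalysed acetal exchange with methanol (MOM cleavage through an oxocarbenium ion) should be much faster at room temperature than ionisation of the aryl prenyl ether, and the acidic medium keeps the freed catechol from air oxidation.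

**Compound list**

1 | 3,4-dihydroxybenzaldehyde | O=Cc1ccc(O)c(O)c1 | starting material
2 | 3-hydroxy-4-(methoxymethoxy)benzaldehyde | COCOc1ccc(C=O)cc1O | intermediate
3 | prenyl bromide (1-bromo-3-methylbut-2-ene) | CC(C)=CCBr | starting material
4 | 4-(methoxymethoxy)-3-[(3-methylbut-2-en-1-yl)oxy]benzaldehyde | CC(C)=CCOc1cc(C=O)ccc1OCOC | intermediate
5 | 4-(methoxymethoxy)-3-[(3-methylbut-2-en-1-yl)oxy]benzoic acid | CC(C)=CCOc1cc(C(=O)O)ccc1OCOC | intermediate
6 | 2,4,5-trihydroxybenzaldehyde | O=Cc1cc(O)c(O)cc1O | starting material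
7 | 2-hydroxy-4,5-bis(methoxymethoxy)benzaldehyde | COCOc1cc(O)c(C=O)cc1OCOC | intermediate
8 | 2-formyl-4,5-bis(methoxymethoxy)phenyl 4-(methoxymethoxy)-3-[(3-methylbut-2-en-1-yl)oxy]benzoate | CC(C)=CCOc1cc(C(=O)Oc2cc(OCOC)c(OCOC)cc2C=O)ccc1OCOC | intermediate
9 | 4,5-bis(methoxymethoxy)-2-({4-(methoxymethoxy)-3-[(3-methylbut-2-en-1-yl)oxy]benzoyl}oxy)benzoic acid | CC(C)=CCOc1cc(C(=O)Oc2cc(OCOC)c(OCOC)cc2C(=O)O)ccc1OCOC | intermediate
10 | 2-(chlorocarbonyl)-4,5-bis(methoxymethoxy)phenyl 4-(methoxymethoxy)-3-[(3-methylbut-2-en-1-yl)oxy]benzoate | CC(C)=CCOc1cc(C(=O)Oc2cc(OCOC)c(OCOC)cc2C(Cl)=O)ccc1OCOC | intermediate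
11 | 2-(trimethylsilyl)ethoxymethyl chloride (SEM chloride) | C[Si](C)(C)CCOCCl | starting material
12 | triphenylphosphine | c1ccc(cc1)P(c1ccccc1)c1ccccc1 | starting material
13 | triphenyl{[2-(trimethylsilyl)ethoxy]methyl}phosphonium chloride | C[Si](C)(C)CCOC[P+](c1ccccc1)(c1ccccc1)c1ccccc1.[Cl-] | intermediate
14 | [2-(trimethylsilyl)ethoxy]methylenetriphenylphosphorane | C[Si](C)(C)CCOC=P(c1ccccc1)(c1ccccc1)c1ccccc1 | intermediate
15 | {2-[4,5-bis(methoxymethoxy)-2-({4-(methoxymethoxy)-3-[(3-methylbut-2-en-1-yl)oxy]benzoyl}oxy)phenyl]-2-oxo-1-[2-(trimethylsilyl)ethoxy]ethyl}triphenylphosphonium chloride (racemic, stereocentre lost on deprotonation) | CC(C)=CCOc1cc(C(=O)Oc2cc(OCOC)c(OCOC)cc2C(=O)C(OCC[Si](C)(C)C)[P+](c2ccccc2)(c2ccccc2)c2ccccc2)ccc1OCOC.[Cl-] | intermediate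
16 | 2-{2-[2-(trimethylsilyl)ethoxy]-2-(triphenyl-λ5-phosphanylidene)acetyl}-4,5-bis(methoxymethoxy)phenyl 4-(methoxymethoxy)-3-[(3-methylbut-2-en-1-yl)oxy]benzoate | CC(C)=CCOc1cc(C(=O)Oc2cc(OCOC)c(OCOC)cc2C(=O)C(OCC[Si](C)(C)C)=P(c2ccccc2)(c2ccccc2)c2ccccc2)ccc1OCOC | intermediate
17 | 6,7-bis(methoxymethoxy)-2-{4-(methoxymethoxy)-3-[(3-methylbut-2-en-1-yl)oxy]phenyl}-3-[2-(trimethylsilyl)ethoxy]-4H-chromen-4-one | CC(C)=CCOc1cc(-c2oc3cc(OCOC)c(OCOC)cc3c(=O)c2OCC[Si](C)(C)C)ccc1OCOC | intermediate
18 | 3-hydroxy-6,7-bis(methoxymethoxy)-2-{4-(methoxymethoxy)-3-[(3-methylbut-2-en-1-yl)oxy]phenyl}-4H-chromen-4-one | CC(C)=CCOc1cc(-c2oc3cc(OCOC)c(OCOC)cc3c(=O)c2O)ccc1OCOC | intermediate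
19 | 3,6,7-trihydroxy-2-{4-hydroxy-3-[(3-methylbut-2-en-1-yl)oxy]phenyl}-4H-chromen-4-one | CC(C)=CCOc1cc(-c2oc3cc(O)c(O)cc3c(=O)c2O)ccc1O | target

**Step count.** Total: 11 steps. Longest linear sequence: 9 steps (steps 1, 2, 3, 5, 6, 7, 9, 10, 11, from 1 to 19).

**Steps most likely to fail**

Step 9 (the one step beyond known chemistry). The α-alkoxy ylide may decompose before acylation or be acylated at oxygen. The hindered olefination onto the electron-rich aryl ester may also stall, so that intermolecular acyl transfer takes over from ring closure. Fallback: set out from aldehyde 4 and condense it (Claisen–Schmidt, KOH, EtOH, rt) with 1-[2-hydroxy-4,5-bis(methoxymethoxy)phenyl]ethan-1-one F1. F1 would be made from purchased 1-(2,4,5-trihydroxyphenyl)ethan-1-one (CC(=O)c1cc(O)c(O)cc1O) by the protocol of step 4. The condensation should give (E)-1-[2-hydroxy-4,5-bis(methoxymethoxy)phenyl]-3-{4-(methoxymethoxy)-3-[(3-methylbut-2-en-1-yl)oxy]phenyl}prop-2-en-1-one F2. Algar–Flynn–Oyamada oxidation of this chalcone (NaOH, 30 % H2O2, MeOH, 0 °C to rt) should give the flavonol rather than an aurone, since the chalcone has no 6'-substituent. Alkaline peroxide leaves the isolated prenyl alkene alone. The sequence comes back to the route at 18, before step 11.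

Step 11. Ionisation of the aryl prenyl ether to the prenyl cation may compete with acetal cleavage, so that the prenyl group is lost along with the MOM groups. Fallback: set out from 18 and treat it with Me3SiOTf and 2,2'-bipyridyl in CH2Cl2 at 0 °C. This non-protic exchange converts aryl MOM ethers into aryl silyl ethers and should give 2-{3-[(3-methylbut-2-en-1-yl)oxy]-4-[(trimethylsilyl)oxy]phenyl}-3,6,7-tris[(trimethylsilyl)oxy]-4H-chromen-4-one F6. Addition of water at neutral pH should hydrolyse the silyl ethers and return the route at target 19.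

Step 10. Fluoride-induced fragmentation of the silylethyl ether may be sluggish, and forcing it with hot basic fluoride may open the pyranone ring. Fallback: set out from acid chloride 10 and treat it with methylenetriphenylphosphorane (2.1 equiv, from Ph3PCH3Br and NaN(SiMe3)2, THF, −78 °C). This should give 2-[2-(triphenyl-λ5-phosphanylidene)acetyl]-4,5-bis(methoxymethoxy)phenyl 4-(methoxymethoxy)-3-[(3-methylbut-2-en-1-yl)oxy]benzoate F3, not isolated. Heating F3 in toluene should close ring C by the known intramolecular ester olefination to 6,7-bis(methoxymethoxy)-2-{4-(methoxymethoxy)-3-[(3-methylbut-2-en-1-yl)oxy]phenyl}-4H-chromen-4-one F4. This ring closure would already be validated on the same substrate if step 9 has worked. Deprotonation of F4 at C3 with LiN(i-Pr)2 in THF at −78 °C and trapping with B(OMe)3 should give dimethyl (6,7-bis(methoxymethoxy)-2-{4-(methoxymethoxy)-3-[(3-methylbut-2-en-1-yl)oxy]phenyl}-4-oxo-4H-chromen-3-yl)boronate F5, not isolated. Oxidation with 30 % H2O2 and AcOH at 0 °C should then return the route at 18.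

**Further compounds**

F1 | step 9 | 1-[2-hydroxy-4,5-bis(methoxymethoxy)phenyl]ethan-1-one | CC(=O)c1cc(OCOC)c(OCOC)cc1O
F2 | step 9 | (E)-1-[2-hydroxy-4,5-bis(methoxymethoxy)phenyl]-3-{4-(methoxymethoxy)-3-[(3-methylbut-2-en-1-yl)oxy]phenyl}prop-2-en-1-one | CC(C)=CCOc1cc(/C=C/C(=O)c2cc(OCOC)c(OCOC)cc2O)ccc1OCOC
F3 | step 10 | 2-[2-(triphenyl-λ5-phosphanylidene)acetyl]-4,5-bis(methoxymethoxy)phenyl 4-(methoxymethoxy)-3-[(3-methylbut-2-en-1-yl)oxy]benzoate | CC(C)=CCOc1cc(C(=O)Oc2cc(OCOC)c(OCOC)cc2C(=O)C=P(c2ccccc2)(c2ccccc2)c2ccccc2)ccc1OCOC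
F4 | step 10 | 6,7-bis(methoxymethoxy)-2-{4-(methoxymethoxy)-3-[(3-methylbut-2-en-1-yl)oxy]phenyl}-4H-chromen-4-one | CC(C)=CCOc1cc(-c2cc(=O)c3cc(OCOC)c(OCOC)cc3o2)ccc1OCOC
F5 | step 10 | dimethyl (6,7-bis(methoxymethoxy)-2-{4-(methoxymethoxy)-3-[(3-methylbut-2-en-1-yl)oxy]phenyl}-4-oxo-4H-chromen-3-yl)boronate | CC(C)=CCOc1cc(-c2oc3cc(OCOC)c(OCOC)cc3c(=O)c2B(OC)OC)ccc1OCOC
F6 | step 11 | 2-{3-[(3-methylbut-2-en-1-yl)oxy]-4-[(trimethylsilyl)oxy]phenyl}-3,6,7-tris[(trimethylsilyl)oxy]-4H-chromen-4-one | CC(C)=CCOc1cc(-c2oc3cc(O[Si](C)(C)C)c(O[Si](C)(C)C)cc3c(=O)c2O[Si](C)(C)C)ccc1O[Si](C)(C)C
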